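**Retrosynthetic overview**
25 ⇒ 22 (esterification at O8) ⇒ 19 (C13 added by lactone-enolate methylation).
19 ⇒ 18 by cutting C7–C8. Compound 18 is an isomer of 19 built from two flat five-membered rings, a 3(2H)-furanone and a butenolide, hinged by the Z-C4=C5 alkene, with a CH2CH2OH arm on C10. A photocatalytic C8–H/C7 radical hydroalkylation closes the ten-membered carbocycle and the nine-membered oxacycle together and sets C7 and C8.
Enabling feature: in the lactone ring O–C6–C7–C11–C12, C7 is β to the carbonyl C12 and its partner C8 bears oxygen. At the butenolide level (C7=C11), C7 therefore accepts the nucleophilic radical that a primary alcohol gives at C8. The planar furanone ring (O, C3, C2, C1, C10) and the Z alkene leave only four rotatable bonds between the two carbons.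
18 ⇒ butenolide by RCM, furanone by gold-catalysed 5-endo-dig closure, C3–C4 by Sonogashira coupling of ynone 6 with iodide 14.
6 ⇐ (R)-citramalic acid (chiral pool; its five carbons become C1, C10, C14, C9, C8). 14 ⇐ acrolein + propynyl Grignard reagent (C6 by lipase resolution). Ring order: furanone, butenolide, then the 10- and 9-membered rings together.

Key step: step 13

Remark: germacrane numbering is used throughout. C1 is the furanone C=O, C2=C3 follows, the ring O lies between C3 and C10, then C4(C15)=C5, C6–O (lactone), C7, C8, C9, C10(C14), C11, C12 (lactone C=O), and C13 (methyl on C11).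
Assumption: 1, 5, 7, 8, 13, 20 and 23 and all reagents and catalysts are taken as commercial.

Step 1
Reactants: 1 (R)-citramalic acid
Product: 2 2-[(4R)-2,2,4-trimethyl-5-oxo-1,3-dioxolan-4-yl]acetic acid
Conditions: Me2C(OMe)2, TsOH·H2O (cat.), acetone, rt
Reagents that add atoms: 2,2-dimethoxypropane COC(C)(C)OC
Why: Acid-catalysed acetonide (1,3-dioxolan-4-one) formation engages only the α-hydroxy acid unit, which alone can close a five-membered ring; this tells the two carboxyl groups apart, and the quaternary centre (future C10, R) comes unchanged from the chiral pool.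

Step 2
Reactants: 2 dioxolanone acid
Product: 3 (5R)-5-(2-hydroxyethyl)-2,2,5-trimethyl-1,3-dioxolan-4-one
Conditions: BH3·THF, THF, 0 °C to rt; then H2O
Reagents that add atoms: none
Why: Chemoselective borane reduction of a free carboxylic acid (via the acyloxyborane) in the presence of the ester-type dioxolanone carbonyl; no stereocentre is touched.

Step 3
Reactants: 3 hydroxyethyl dioxolanone
Product: 4 (5R)-5-[2-(tert-butyldimethylsilyloxy)ethyl]-2,2,5-trimethyl-1,3-dioxolan-4-one
Conditions: TBSCl, imidazole, CH2Cl2, 0 °C to rt
Reagents that add atoms: tert-butyldimethylsilyl chloride CC(C)(C)[Si](C)(C)Cl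
Why: Standard silylation of a primary alcohol, done at once so that 3 cannot translactonise; it keeps O8 out of the later alkyne chemistry.

Step 4
Reactants: 4 silyl ether dioxolanone; 5 ethynylmagnesium bromide
Product: 6 (4R)-6-(tert-butyldimethylsilyloxy)-4-hydroxy-4-methylhex-1-yn-3-one
Conditions: 5 (1.3 equiv), THF, −78 to −30 °C; then pH 7 buffer
Reagents that add atoms: none
Why: Acetylide addition to an activated, non-enolisable ester (1,3-dioxolan-4-one): the tetrahedral magnesium alkoxide should survive at low temperature and collapse only on work-up with loss of acetone, which stops the reaction at the α′-hydroxy ynone.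

Step 5
Reactants: 7 acrolein; 8 1-propynylmagnesium bromide
Product: 9 (±)-hex-1-en-4-yn-3-ol
Conditions: THF, −78 to 0 °C; then H2O
Reagents that add atoms: none
Why: 1,2-Addition of an alkynyl Grignard reagent to an enal; the racemic carbinol carbon is the future C6.

Step 6
Reactants: 9 (±)-hex-1-en-4-yn-3-ol
Product: 11 (±)-(4Z)-5-iodohexa-1,4-dien-3-ol, via cyclic alkenylaluminate 10 (not isolated)
Conditions: Red-Al, THF, 0 °C to rt; then I2, THF, −78 to 0 °C; then H2O
Reagents that add atoms: iodine II; Red-Al [Na+].[AlH2-](OCCOC)OCCOC (its atoms stay only in 10)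
Why: Hydroxyl-directed trans-hydroalumination of a propargylic alcohol followed by iodinolysis with retention: aluminium ends on the distal alkyne carbon within the five-membered chelate 10, so iodine (the later C3 position) and C6 are cis on the new C4=C5 bond (Z), and the isolated vinyl group does not react.

Step 7
Reactants: 11 (±)-(4Z)-5-iodohexa-1,4-dien-3-ol
Product: 12 (3S,4Z)-5-iodohexa-1,4-dien-3-ol
Conditions: Burkholderia cepacia lipase, vinyl acetate, MTBE, 30 °C, to slightly beyond half conversion; chromatography
Reagents that add atoms: none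
Why: Lipase-catalysed kinetic resolution by irreversible transesterification: by the empirical size rule for secondary alcohols (large iodoalkenyl against medium vinyl) the R enantiomer should be acetylated, and the S alcohol, which has the spatial arrangement of C6 of the target, should be left.

Step 8
Reactants: 12 (3S,4Z)-5-iodohexa-1,4-dien-3-ol; 13 acryloyl chloride
Product: 14 (3S,4Z)-5-iodohexa-1,4-dien-3-yl prop-2-enoate
Conditions: iPr2NEt, CH2Cl2, −20 to 0 °C
Reagents that add atoms: none
Why: O-Acylation with an acid chloride; the C6–O bond is not broken, so the configuration is retained, and O6 is blocked before the ynone appears, so no furan can form from a Z-enynol.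

Step 9
Reactants: 14 iodo dienyl acrylate; 6 hydroxy ynone
Product: 15 (3S,4Z,9R)-11-(tert-butyldimethylsilyloxy)-9-hydroxy-5,9-dimethyl-8-oxoundeca-1,4-dien-6-yn-3-yl prop-2-enoate
Conditions: PdCl2(PPh3)2 (cat.), CuI (cat.), Et3N, THF, 0 °C to rt
Reagents that add atoms: none
Why: Sonogashira coupling forms C3–C4: oxidative addition into the alkenyl C–I bond and reductive elimination go with retention, so the Z geometry of C4=C5 is kept, and oxidative addition is expected to be much faster than ionisation of the allylic ester.

Step 10
Reactants: 15 enynone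
Product: 16 (2R)-2-[2-(tert-butyldimethylsilyloxy)ethyl]-2-methyl-5-[(2Z,4S)-4-(acryloyloxy)hexa-2,5-dien-2-yl]furan-3(2H)-one
Conditions: Ph3PAuNTf2 (cat.), CH2Cl2, rt
Reagents that add atoms: none
Why: Gold(I)-catalysed 5-endo-dig hydroalkoxylation of an α′-hydroxy ynone, a known entry to 3(2H)-furanones: the only free hydroxyl (on C10) adds to the β-carbon C3 of the activated alkyne and closes the furanone ring without touching C10 or C6.

Step 11
Reactants: 16 furanone acrylate
Product: 17 (2R)-2-[2-(tert-butyldimethylsilyloxy)ethyl]-2-methyl-5-{(1Z)-1-[(2S)-5-oxo-2,5-dihydrofuran-2-yl]prop-1-en-2-yl}furan-3(2H)-one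
Conditions: Grubbs II catalyst (cat.), 1,4-benzoquinone (cat.), CH2Cl2 (dilute), 40 °C
Reagents that add atoms: none
Why: Ring-closing metathesis of an allylic acrylate to a 2(5H)-furanone: the carbene loads on the monosubstituted vinyl group and closes on the acrylate, the trisubstituted C4=C5 and C2=C3 bonds are inert, and the neutral medium spares the acidic C6–H.

Step 12
Reactants: 17 silyl ether butenolide
Product: 18 (2R)-2-(2-hydroxyethyl)-2-methyl-5-{(1Z)-1-[(2S)-5-oxo-2,5-dihydrofuran-2-yl]prop-1-en-2-yl}furan-3(2H)-one
Conditions: HF·pyridine, THF, 0 °C to rt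
Reagents that add atoms: none
Why: Fluoride cleavage of a primary silyl ether under weakly acidic conditions, chosen because C6–H (γ-hydrogen of the butenolide and vinylogous to the furanone carbonyl) does not tolerate base.

Step 13
Reactants: 18 seco-alcohol
Product: 19 (6R,7R,8R,10R)-8-hydroxy-1-oxo-3,10-epoxy-13-norgermacra-2,4Z-dien-12,6-olide
Conditions: (nBu4N)4W10O32 (cat.), MeCN (0.01 M, degassed), 390 nm LED, 20 °C
Reagents that add atoms: none
Why: Proposed new method: photoexcited decatungstate abstracts a hydridic α-hydroxy C8–H of 18 (the other C–H bonds lie on or next to electron-poor π systems and are polarity-mismatched for this electrophilic abstractor), the nucleophilic hydroxyalkyl radical adds to C7, the β-carbon of the butenolide, and the electrophilic C11 radical takes hydrogen back from the reduced cluster, so that 18 is isomerised to 19 with no stoichiometric reagent. The closest known reaction types are the decatungstate- or aryl-ketone-photocatalysed Giese-type addition of alcohols to 2(5H)-furanones and other electron-poor alkenes, which is intermolecular, and reductive radical macrocyclisation onto enoates; their use for a medium ring is what is new. The one bond closes the ten-membered carbocycle C1–C10 in the 10-exo-trig mode (radical left outside on C11) and, through the furanone oxygen, the nine-membered oxacycle in the 9-exo-trig mode, only the four bonds C3–C4, C5–C6, C9–C10 and C8–C9 must be frozen, and a radical that is quenched before closure merely returns 18, so a slow closure costs light and not material. C7 is controlled by C6: the radical enters the butenolide face opposite to the C5 branch, as in intermolecular radical additions to 5-substituted butenolides, which gives the trans-fused lactone (7R). C8 is controlled by the tether: it holds C9 roughly antiperiplanar to C6 along the forming bond, so the hydroxyl lies either above the lactone ring or outside next to H7, and the outside rotamer gives 8R. The step needs addition at C7 and not at the dienone, which is secured because attack at C3 would build a strained 7-oxanorbornanone and destroy the vinylogous ester, while attack at C5 would place the s-trans C10–O–C3–C4 unit in a seven-membered ring, and it needs light that only the catalyst absorbs (390 nm, beyond the dienone band).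

Step 14
Reactants: 19 tricyclic alcohol; 20 iodomethane
Product: 22 (6R,7R,8R,10R,11S)-8-hydroxy-1-oxo-3,10-epoxygermacra-2,4Z-dien-12,6-olide, via dilithium alkoxide enolate 21 (not isolated)
Conditions: LiHMDS (2.2 equiv), THF, −78 °C; then MeI, −78 to −40 °C; then AcOH
Reagents that add atoms: lithium hexamethyldisilazide [Li]N([Si](C)(C)C)[Si](C)(C)C (lithium, in 21 only)
Why: Kinetic alkylation of a γ-lactone enolate (the first equivalent of base goes to the 8-OH): iodomethane approaches C11 from the face opposite to the C8 branch on the neighbouring C7, the usual trans-α,β selectivity of β-substituted butyrolactone enolates, which gives 11S; the furanone carbonyl has no α-hydrogen and cannot enolise.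

Step 15
Reactants: 22 deacyl compound; 23 angelic acid
Product: 25 target (8-O-angelate of 22), via mixed anhydride 24 (not isolated)
Conditions: 23, 2,4,6-Cl3C6H2COCl, Et3N, toluene, rt; then 22, toluene, 80 °C
Reagents that add atoms: 2,4,6-trichlorobenzoyl chloride O=C(Cl)c1c(Cl)cc(Cl)cc1Cl (its atoms stay only in 24)
Why: Mixed-anhydride (Yamaguchi-type) esterification without nucleophilic catalyst: the alcohol attacks the unhindered angeloyl carbonyl of 24, leaving out the acid chloride and DMAP avoids Z to E isomerisation of the angeloyl unit, and the C8–O bond is not broken.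

**Compound list**
1 | (R)-citramalic acid | C[C@@](O)(CC(=O)O)C(=O)O | starting material
2 | 2-[(4R)-2,2,4-trimethyl-5-oxo-1,3-dioxolan-4-yl]acetic acid | C[C@]1(CC(=O)O)OC(C)(C)OC1=O | intermediate
3 | (5R)-5-(2-hydroxyethyl)-2,2,5-trimethyl-1,3-dioxolan-4-one | C[C@]1(CCO)OC(C)(C)OC1=O | intermediate
4 | (5R)-5-[2-(tert-butyldimethylsilyloxy)ethyl]-2,2,5-trimethyl-1,3-dioxolan-4-one | C[C@]1(CCO[Si](C)(C)C(C)(C)C)OC(C)(C)OC1=O | intermediate
5 | ethynylmagnesium bromide | C#C[Mg]Br | starting material
6 | (4R)-6-(tert-butyldimethylsilyloxy)-4-hydroxy-4-methylhex-1-yn-3-one | CC(C)(C)[Si](C)(C)OCC[C@@](C)(O)C(=O)C#C | intermediate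
7 | acrolein | C=CC=O | starting material
8 | 1-propynylmagnesium bromide | CC#C[Mg]Br | starting material
9 | (±)-hex-1-en-4-yn-3-ol | C=CC(O)C#CC | intermediate
10 | sodium cyclic alkenylaluminate (1,2-oxaluminole chelate, racemic) | [Na+].C=CC1C=C(C)[Al-](OCCOC)(OCCOC)O1 | intermediate
11 | (±)-(4Z)-5-iodohexa-1,4-dien-3-ol | C/C(I)=C/C(O)C=C | intermediate
12 | (3S,4Z)-5-iodohexa-1,4-dien-3-ol | C/C(I)=C/[C@H](C=C)O | intermediate
13 | acryloyl chloride | C=CC(=O)Cl | starting material
14 | (3S,4Z)-5-iodohexa-1,4-dien-3-yl prop-2-enoate | C/C(I)=C/[C@H](C=C)OC(=O)C=C | intermediate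
15 | (3S,4Z,9R)-11-(tert-butyldimethylsilyloxy)-9-hydroxy-5,9-dimethyl-8-oxoundeca-1,4-dien-6-yn-3-yl prop-2-enoate | CC(C)(C)[Si](C)(C)OCC[C@@](C)(O)C(=O)C#C/C(C)=C\[C@H](C=C)OC(=O)C=C | intermediate
16 | (2R)-2-[2-(tert-butyldimethylsilyloxy)ethyl]-2-methyl-5-[(2Z,4S)-4-(acryloyloxy)hexa-2,5-dien-2-yl]furan-3(2H)-one | CC(C)(C)[Si](C)(C)OCC[C@@]1(C)OC(=CC1=O)/C(C)=C\[C@H](C=C)OC(=O)C=C | intermediate
17 | (2R)-2-[2-(tert-butyldimethylsilyloxy)ethyl]-2-methyl-5-{(1Z)-1-[(2S)-5-oxo-2,5-dihydrofuran-2-yl]prop-1-en-2-yl}furan-3(2H)-one | CC(C)(C)[Si](C)(C)OCC[C@@]1(C)OC(=CC1=O)/C(C)=C\[C@H]1OC(=O)C=C1 | intermediate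
18 | (2R)-2-(2-hydroxyethyl)-2-methyl-5-{(1Z)-1-[(2S)-5-oxo-2,5-dihydrofuran-2-yl]prop-1-en-2-yl}furan-3(2H)-one | OCC[C@@]1(C)OC(=CC1=O)/C(C)=C\[C@H]1OC(=O)C=C1 | intermediate
19 | (6R,7R,8R,10R)-8-hydroxy-1-oxo-3,10-epoxy-13-norgermacra-2,4Z-dien-12,6-olide | O[C@@H]1C[C@@]2(C)OC(=CC2=O)/C(C)=C\[C@H]2OC(=O)C[C@@H]21 | intermediate
20 | iodomethane | CI | starting material
21 | dilithium 8-alkoxide/C11–C12 enolate of 19 | [Li+].[Li+].[O-][C@@H]1C[C@@]2(C)OC(=CC2=O)/C(C)=C\[C@H]2OC([O-])=C[C@@H]21 | intermediate
22 | (6R,7R,8R,10R,11S)-8-hydroxy-1-oxo-3,10-epoxygermacra-2,4Z-dien-12,6-olide | O[C@@H]1C[C@@]2(C)OC(=CC2=O)/C(C)=C\[C@H]2OC(=O)[C@@H](C)[C@@H]21 | intermediate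
23 | angelic acid, (Z)-2-methylbut-2-enoic acid | C/C=C(/C)C(=O)O | starting material
24 | angelic 2,4,6-trichlorobenzoic anhydride | C/C=C(/C)C(=O)OC(=O)c1c(Cl)cc(Cl)cc1Cl | intermediate
25 | target, (6R,7R,8R,10R,11S)-8-angeloyloxy-1-oxo-3,10-epoxygermacra-2,4Z-dien-12,6-olide | C/C=C(/C)C(=O)O[C@@H]1C[C@@]2(C)OC(=CC2=O)/C(C)=C\[C@H]2OC(=O)[C@@H](C)[C@@H]21 | target

**Total step count:** 15. **Longest linear sequence:** 11 steps (steps 5 to 15).

**Steps most likely to fail**

1. Step 13 (key step).
What may go wrong:
- Ring closure may be slower than oxidation of the hydroxyalkyl radical by the ground-state catalyst.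
- Hydrogen abstraction from the doubly activated C6–H would erode the C6 configuration.
- The C4=C5 bond may photoisomerise from Z to E.
- Facial selectivity at C8 may be poor.

Fallback (known chemistry): it sets out from 18. Dess–Martin oxidation gives the seco-aldehyde F1. Slow addition of F1 to SmI2 and t-BuOH in THF (−78 to 0 °C, high dilution) closes the same bond by a ketyl–olefin reductive cyclisation. This aldehyde/enoate coupling is known up to medium rings, and the ketyl oxygen is oriented away from the enoate. Protonation of the samarium enolate and alkoxide brings the route back at 19.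

2. Step 14.
What may go wrong:
- Deprotonation at C6–H (vinylogous to the furanone carbonyl) may compete with lactone enolisation.
- The alkoxide or the enolate may attack the furanone across the ring.
- Double alkylation may occur.

Fallback: C13 is carried from the start, and C11 is set by equilibration instead of alkylation. It sets out from 12.
- Methacryloyl chloride gives the methacrylate F2.
- Sonogashira coupling with 6 gives the enynone F3.
- Gold catalysis gives the furanone F4.
- RCM gives the silylated 3-methylbutenolide F5.
- HF·pyridine gives the seco-alcohol F6.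
- Irradiation as in step 13 should give the 11-epimer F7, because hydrogen is delivered to C11 opposite to the C8 branch.
- DBU in toluene at 80 °C equilibrates C11 to the more stable trans-α,β arrangement, which brings the route back at 22.

3. Step 9.
What may go wrong:
- Amine and copper may degrade the terminal ynone by Michael addition, oxidative dimerisation or self-cyclisation.
- Pd(0) may slowly ionise the bis-allylic acrylate.

Fallback: the terminal ynone is avoided. It sets out from 4. Lithium (tributylstannyl)acetylide (from ethynyltributylstannane and LDA) adds to the dioxolanone and gives the alkynylstannane F8. A Stille coupling of F8 with 14 (Pd2(dba)3, AsPh3, THF, rt, no amine and no copper) brings the route back at 15.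

**Further compounds**
F1 | step 13 | seco-aldehyde, 2-[(2R)-2-methyl-3-oxo-5-{(1Z)-1-[(2S)-5-oxo-2,5-dihydrofuran-2-yl]prop-1-en-2-yl}-2,3-dihydrofuran-2-yl]acetaldehyde | O=CC[C@@]1(C)OC(=CC1=O)/C(C)=C\[C@H]1OC(=O)C=C1
F2 | step 14 | (3S,4Z)-5-iodohexa-1,4-dien-3-yl 2-methylprop-2-enoate | C/C(I)=C/[C@H](C=C)OC(=O)C(C)=C
F3 | step 14 | methacrylate analogue of enynone 15 | CC(C)(C)[Si](C)(C)OCC[C@@](C)(O)C(=O)C#C/C(C)=C\[C@H](C=C)OC(=O)C(C)=C
F4 | step 14 | methacrylate analogue of furanone 16 | CC(C)(C)[Si](C)(C)OCC[C@@]1(C)OC(=CC1=O)/C(C)=C\[C@H](C=C)OC(=O)C(C)=C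
F5 | step 14 | 3-methylbutenolide analogue of 17 | CC(C)(C)[Si](C)(C)OCC[C@@]1(C)OC(=CC1=O)/C(C)=C\[C@H]1OC(=O)C(C)=C1
F6 | step 14 | 3-methylbutenolide analogue of 18 | OCC[C@@]1(C)OC(=CC1=O)/C(C)=C\[C@H]1OC(=O)C(C)=C1
F7 | step 14 | 11-epimer of 22 (6R,7R,8R,10R,11R) | O[C@@H]1C[C@@]2(C)OC(=CC2=O)/C(C)=C\[C@H]2OC(=O)[C@H](C)[C@@H]21
F8 | step 9 | (4R)-6-(tert-butyldimethylsilyloxy)-4-hydroxy-4-methyl-1-(tributylstannyl)hex-1-yn-3-one | CC(C)(C)[Si](C)(C)OCC[C@@](C)(O)C(=O)C#C[Sn](CCCC)(CCCC)CCCC
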